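## Analysis of the target

The target is a cis-fused 3,7-dioxabicyclo[3.3.0]octan-8-one. A γ-lactone (ring B: C8 carbonyl, O7, C6, C5, C1) shares the C1–C5 bond with an oxolane (ring A: C1, C2, O3, C4, C5); C6 carries the 3,4,5-trihydroxyphenyl ring and C2 the 3,4-dihydroxyphenyl ring, and this numbering is used for every intermediate below. The four stereocentres C2, C1, C5 and C6 are contiguous, with configuration (1S,2S,5R,6S): H1 and H5 are cis, and both aryl groups lie on the convex face, each cis to the neighbouring ring-fusion hydrogen. The sensitive groups are the pyrogallol and catechol units (air oxidation, worst in base), the two benzylic C–O bonds C2–O3 and C6–O7 that sit para to oxygen substituents (ionisation in acid, hydrogenolysis), and the lactone with its acidic C1–H. The two halves differ, so no dimerisation of one cinnamyl unit applies, and four adjacent centres must be set one after another on a small skeleton. A particular trap is C1: C2 and C4 are cis on ring B, whereas the enolate of a lactone closed on O7 would take an electrophile anti to C4. The strategy rests on the chain O3–C4–C5–C6, which is the oxygen and three contiguous carbons of a furan, and on C1–C8, which is a carbene carbon with its ester carbon. Cyclopropanation of the 4,5-bond of a furan-2-carboxylate therefore assembles C4, C5, C6, O3, C1 and C8 in one step with C5 stereodefined, and the extra C1–C4 bond is one that a retro-aldol reaction can cut later.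

## Retrosynthetic reasoning

**21 from 20.** The five phenols are carried as benzyl ethers and released last. Benzyl survives organometallic, basic, hydride and mildly acidic steps, and the free polyphenol would not survive most of them. The forward step must cleave five aryl O–CH2Ph bonds without touching the benzylic C2–O3 and C6–O7 bonds.

**20 from 18 (through 19), and 18 from 16.** The lactone C8–O7 bond is cut to the γ-hydroxy acid 19, which is stored as its O7 silyl ether 18, and the carboxyl group is taken back to the primary alcohol of 16. Closing ring B last, on an oxolane that already holds C8 and C6 cis, makes the cis ring fusion automatic. The forward oxidation has to pass the aldehyde stage 17 without epimerising C1.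

**16 from 15.** The benzylic ether bond C2–O3 is cut, giving triol 15 with a carbinol at C2. This bond is chosen because an electron-rich benzylic carbinol closes by an SN1 path that sets C2 under substrate control and makes the configuration of the carbinol irrelevant. O7 stays silylated, so that O3 is the only hydroxyl able to form a five-membered ring.

**15 from 14.** The diol is taken back to a lactone closed on O3, not on O7. This is the central stereochemical decision. In 14 the enolate carbon C1 lies in a ring with C5, whose only substituent is the C6 side chain. An aldehyde enters anti to that chain, and this 3,4-trans relation is exactly the one that becomes the cis fusion of 21 once C8 is tied to O7. The price is that O3 is locked in the lactone, so the lactone is reduced before ring A is closed. An acid-promoted acyl shift from O3 to O7 in one flask is not relied on: the C2 cation would then form while no oxygen can reach it, next to an electron-rich arene and an acidic C1–H.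

**14 from 12 and 13.** The C1–C2 bond is cut by an aldol disconnection. It joins the second aryl fragment in one step and needs no control at C2.

**12 from 9 (through 10 and 11).** The lactone C8–O3 bond is opened, the C4 carbinol becomes an aldehyde, and the C1–C4 bond is re-formed on paper to give the donor–acceptor cyclopropane 9. This gains a rigid carrier in which C5 is fixed and C6 can be set beside it. The forward reaction has to free the cyclopropanol, let it open by retro-aldol, and reduce the aldehyde 10 before C5 can enolise; O7 is silylated so that the lactone must close on O3.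

**9 from 8, and 8 from 4 and 5.** The C6–aryl bond is cut. The aryl group is delivered as the titanium reagent 7, made from 5 through the magnesium reagent 6, because 6 itself would also attack the oxalate of 4. C6 is set by 1,2-induction from the cyclopropane.

**4 from 3.** The formyl group and the oxalate are joined back to the enol ether double bond of 3. Oxidative cleavage of this one alkene unveils C6 as an aldehyde and leaves the cyclopropanol acylated.

**3 from 1 and 2.** Both cyclopropane bonds at the carbene carbon (C1–C5 and C1–C4) are cut. The forward step is an enantioselective carbene transfer to the unsubstituted double bond of the furan; it sets C5 absolutely and is the only source of absolute configuration in the route.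

## Alternatives that were turned down

**Alternative 1: conjugate addition and aldol on a chiral butenolide.** The disconnection cuts C5–C6 and C1–C2. The lithium derivative of the aryl dithiane A2 adds to the β-carbon of the menthyloxy butenolide A1, and the lactone enolate is trapped with aldehyde 13 to give A3. In its favour, two C–C bonds form in one flask from three components, C5 and C1 are set by the acetal auxiliary, and the aldol uses the same anti logic as the chosen route; on convergence it is stronger. Against it, C6 arrives at the ketone oxidation level and C4 as an acetal. The dithiane must be removed in the presence of five benzyl ethers and two electron-rich rings, the ketone must be reduced with uncertain 1,2-induction to set C6 late, and C4 must be reduced to a methylene. The auxiliary is stoichiometric and A1 must be obtained as one epimer. The chosen route sets C6 early at the right oxidation level and C5 by a catalyst, at a similar step count once these corrections are added.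

**Alternative 2: intramolecular ketene–styrene cycloaddition, then oxygen insertion.** The disconnection cuts C1–C5 and C8–C6, and O7 is inserted afterwards. The acid chloride A4 gives the ketene A5 with an amine base, A5 adds to its tethered (E)-styrene to give the cyclobutanone A6, and a Baeyer–Villiger reaction should then move the benzylic carbon C6 onto oxygen. In its favour, the whole carbon skeleton and ring A form in one step, the ring fusion is cis by necessity, the alkene geometry gives the C5/C6 relation, and the step count is lower than in the chosen route. Against it, the polarity is mismatched: the ketene carbonyl carbon C8 must bond to the benzylic carbon C6, whereas the styrene is nucleophilic at C5, so bridged regiochemistry is a real threat. The β-alkoxy acid chloride can also lose its cinnamyl alkoxide by elimination under the base. The only control element is C2, which must be made enantioenriched beforehand at an ionisable benzylic ether and whose influence on the facial selectivity is unproven. The chosen route is longer but assigns each stereocentre to a separate, understood control element.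

**Alternative 3: radical cascade from an epoxide onto a cinnamyl acetal.** The disconnection cuts C1–C5 and O3–C2. A trivalent titanium reductant opens the epoxide of A7 to a radical at C5, which cyclises onto C1; the benzylic radical at C2 is oxidised and the titanium-bound O3 closes onto C2, giving the bicyclic acetal A8. In its favour, both rings and two bonds form in one operation under mild conditions, the closure at C2 should place the aryl group exo, and the bicycle is reached in fewer steps than in the chosen route. Against it, the C5 radical loses the configuration of the epoxide, so C1, C5 and C2 are all set in one radical step with only C6 and a scrambled acetal centre as control. The absolute configuration needs an enantioenriched epoxy alcohol, typically from a resolution. The titanium reagent is used in excess, and A8 must still be oxidised from acetal to lactone in the presence of electron-rich arenes. The chosen route gives up this brevity for stepwise control of all four centres.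

Key step: step 1

Assumption: the (R,R)-configured ligand is taken to deliver the (1R,5R,6R) adduct 3 (if the sense is the opposite, its antipode is used), and 5 and 13 are taken as purchasable.

## Route

Step 1
Reactants: 1 methyl furan-2-carboxylate; 2 ethyl diazoacetate
Product: 3 6-ethyl 3-methyl (1R,5R,6R)-2-oxabicyclo[3.1.0]hex-3-ene-3,6-dicarboxylate
Conditions: (CuOTf)2·C6H6 (1 mol%), (R,R)-iPr-box [2,2'-(propane-2,2-diyl)bis((4R)-4-isopropyl-4,5-dihydrooxazole), 1.2 mol%], CH2Cl2, 0 °C, slow addition of 2; recrystallisation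
Reagents that add atoms: none
Why: The monovalent copper complex decomposes 2 to an electrophilic copper carbene, which adds in a concerted, asynchronous [2+1] fashion to the 4,5-double bond of 1, the more electron-rich and less hindered alkene of the furan (the 2,3-bond is deactivated by the ester). The closest known reaction type is the copper–bis(oxazoline) asymmetric cyclopropanation of furan-2-carboxylates with diazoacetates. The three-membered ring closes by syn addition of the carbene carbon to both alkene carbons on one face, so the ring-fusion carbons of 3 (bicycle C1 and C5, target C4 and C5) are necessarily cis. Their absolute configuration depends on which enantioface of the alkene meets the carbene, and this is dictated by the C2-symmetric ligand, whose isopropyl groups leave one quadrant open for the furan. The configuration at the carbene carbon (bicycle C6, target C1, ester exo) follows from the approach in which the carbene ester points away from the furan ring. The step needs regioselectivity, secured by the ester of 1, and exo and enantioselectivity, secured by the ligand; the ester on the enol ether also protects the adduct against ring opening to a dienal. Slow addition of 2 should suppress carbene dimerisation, and recrystallisation of 3 should raise the enantiomeric purity.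

Step 2
Reactants: 3 6-ethyl 3-methyl (1R,5R,6R)-2-oxabicyclo[3.1.0]hex-3-ene-3,6-dicarboxylate
Product: 4 ethyl (1R,2R,3R)-2-formyl-3-[(methoxyoxalyl)oxy]cyclopropane-1-carboxylate
Conditions: O3, CH2Cl2, −78 °C; then Me2S, −78 °C to rt
Reagents that add atoms: ozone, [O-][O+]=O
Why: Ozonolysis with reductive work-up; the only alkene is the enol ether, which is cleaved to the formyl group (C6) and the mixed oxalate that keeps the cyclopropanol acylated. No stereocentre is touched.

Step 3
Reactants: 4 ethyl (1R,2R,3R)-2-formyl-3-[(methoxyoxalyl)oxy]cyclopropane-1-carboxylate; 5 5-bromo-1,2,3-tris(benzyloxy)benzene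
Product: 8 ethyl (1R,2S,3R)-2-{(S)-hydroxy[3,4,5-tris(benzyloxy)phenyl]methyl}-3-[(methoxyoxalyl)oxy]cyclopropane-1-carboxylate, via arylmagnesium bromide 6 (not isolated), via aryltitanium triisopropoxide 7 (not isolated)
Conditions: 5, Mg, THF, 45 °C; ClTi(OiPr)3, −78 to −40 °C; then 4, −78 to −20 °C; aq NH4Cl
Reagents that add atoms: none
Why: Aryltitanium triisopropoxides add to aldehydes and leave esters and the electrophilic oxalate alone, which the Grignard reagent 6 itself would not. C6 is set by 1,2-induction (Felkin–Anh model): the ring bond to the oxalate-bearing carbon lies anti to the incoming aryl group, the formyl oxygen sits over the ring, and attack comes from the side of the ester-bearing carbon, away from the cis oxalate, giving the (S)-carbinol. This is the sense that leads to trans-4,5-disubstituted butanolides in this substrate class.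

Step 4
Reactants: 8 ethyl (1R,2S,3R)-2-{(S)-hydroxy[3,4,5-tris(benzyloxy)phenyl]methyl}-3-[(methoxyoxalyl)oxy]cyclopropane-1-carboxylate
Product: 9 ethyl (1R,2R,3R)-2-{(S)-[tert-butyl(dimethyl)silyl]oxy[3,4,5-tris(benzyloxy)phenyl]methyl}-3-[(methoxyoxalyl)oxy]cyclopropane-1-carboxylate
Conditions: TBSOTf, 2,6-lutidine, CH2Cl2, −78 to 0 °C
Reagents that add atoms: tert-butyldimethylsilyl trifluoromethanesulfonate, CC(C)(C)[Si](C)(C)OS(=O)(=O)C(F)(F)F
Why: Silylation under buffered, non-nucleophilic conditions that spare the oxalate and the cyclopropylcarbinol. The silyl ether blocks O7, so that the lactone of step 5 must close on O3 and only O3 can close ring A in step 8.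

Step 5
Reactants: 9 ethyl (1R,2R,3R)-2-{(S)-[tert-butyl(dimethyl)silyl]oxy[3,4,5-tris(benzyloxy)phenyl]methyl}-3-[(methoxyoxalyl)oxy]cyclopropane-1-carboxylate
Product: 12 (4R)-4-{(S)-[tert-butyl(dimethyl)silyl]oxy[3,4,5-tris(benzyloxy)phenyl]methyl}oxolan-2-one, via oxo ester 10 (not isolated), via hydroxy ester 11 (not isolated)
Conditions: NaBH4, Ba(OH)2·8H2O, MeOH–THF, −10 to 0 °C; AcOH; then PPTS, PhMe, 40 °C
Reagents that add atoms: none
Why: Hydroxide removes the oxalate, and the freed cyclopropanolate of this donor–acceptor cyclopropane opens by retro-aldol cleavage of the C1–C4 bond to the γ-oxo ester 10. The borohydride present from the start should reduce the aldehyde faster than C5 can enolise, and the γ-hydroxy ester 11 lactonises onto O3. C5 and C6 are carried through unchanged.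

Step 6
Reactants: 12 (4R)-4-{(S)-[tert-butyl(dimethyl)silyl]oxy[3,4,5-tris(benzyloxy)phenyl]methyl}oxolan-2-one; 13 3,4-bis(benzyloxy)benzaldehyde
Product: 14 (3S,4R)-3-{[3,4-bis(benzyloxy)phenyl](hydroxy)methyl}-4-{(S)-[tert-butyl(dimethyl)silyl]oxy[3,4,5-tris(benzyloxy)phenyl]methyl}oxolan-2-one (both carbinol epimers)
Conditions: LiN(iPr)2, THF, −78 °C; then 13, −78 °C; AcOH, −78 °C
Reagents that add atoms: none
Why: Aldol addition of the lithium enolate of a β-substituted γ-butyrolactone; the aldehyde enters anti to the bulky C5 side chain, which sets C1 (3,4-trans). The carbinol carbon C2 is not controlled and need not be, since its configuration is erased in step 8.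

Step 7
Reactants: 14 (3S,4R)-3-{[3,4-bis(benzyloxy)phenyl](hydroxy)methyl}-4-{(S)-[tert-butyl(dimethyl)silyl]oxy[3,4,5-tris(benzyloxy)phenyl]methyl}oxolan-2-one
Product: 15 (2R,3R)-2-{(S)-[tert-butyl(dimethyl)silyl]oxy[3,4,5-tris(benzyloxy)phenyl]methyl}-3-{[3,4-bis(benzyloxy)phenyl](hydroxy)methyl}butane-1,4-diol (both carbinol epimers)
Conditions: LiBH4, THF–MeOH, 0 °C to rt
Reagents that add atoms: none
Why: Borohydride reduction of a γ-lactone to the 1,4-diol. It frees O3, which the lactone of 14 holds, and leaves the silyl ether, the benzyl ethers and all stereocentres untouched.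

Step 8
Reactants: 15 (2R,3R)-2-{(S)-[tert-butyl(dimethyl)silyl]oxy[3,4,5-tris(benzyloxy)phenyl]methyl}-3-{[3,4-bis(benzyloxy)phenyl](hydroxy)methyl}butane-1,4-diol
Product: 16 [(2S,3R,4R)-2-[3,4-bis(benzyloxy)phenyl]-4-{(S)-[tert-butyl(dimethyl)silyl]oxy[3,4,5-tris(benzyloxy)phenyl]methyl}oxolan-3-yl]methanol
Conditions: CSA (10 mol%), CH2Cl2, 0 °C
Reagents that add atoms: none
Why: SN1 cycloetherification: acid ionises the 3,4-dialkoxybenzylic alcohol, and O3 is the only hydroxyl that can reach the cation through a five-membered transition state (O7 is silylated, the C8 hydroxyl would give an oxetane), so capture by oxygen should outrun attack by the neighbouring arene. C2 is created here under substrate control: the planar cation closes with its aryl group trans to the C8 arm on C1 (least allylic strain, and the more stable 2,3-trans oxolane), whichever epimer of 15 enters.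

Step 9
Reactants: 16 [(2S,3R,4R)-2-[3,4-bis(benzyloxy)phenyl]-4-{(S)-[tert-butyl(dimethyl)silyl]oxy[3,4,5-tris(benzyloxy)phenyl]methyl}oxolan-3-yl]methanol
Product: 18 (2S,3S,4R)-2-[3,4-bis(benzyloxy)phenyl]-4-{(S)-[tert-butyl(dimethyl)silyl]oxy[3,4,5-tris(benzyloxy)phenyl]methyl}oxolane-3-carboxylic acid, via aldehyde 17 (not isolated)
Conditions: TEMPO (20 mol%), PhI(OAc)2, MeCN–H2O, rt
Reagents that add atoms: water, O
Why: Oxoammonium (TEMPO) oxidation of the primary alcohol through aldehyde 17 and its hydrate to the carboxylic acid. No secondary alcohol is free, and the short-lived aldehyde should keep its configuration at C1.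

Step 10
Reactants: 18 (2S,3S,4R)-2-[3,4-bis(benzyloxy)phenyl]-4-{(S)-[tert-butyl(dimethyl)silyl]oxy[3,4,5-tris(benzyloxy)phenyl]methyl}oxolane-3-carboxylic acid
Product: 20 (1S,2S,5R,6S)-2-[3,4-bis(benzyloxy)phenyl]-6-[3,4,5-tris(benzyloxy)phenyl]-3,7-dioxabicyclo[3.3.0]octan-8-one, via hydroxy acid 19 (not isolated)
Conditions: HF·pyridine, THF, 0 °C to rt; then PPTS, CH2Cl2, rt
Reagents that add atoms: none
Why: Fluoride removes the silyl ether, and the γ-hydroxy acid 19, whose carboxyl and carbinol arms are cis on ring A, lactonises to the cis-fused lactone. C6 keeps its configuration because the C6–O7 bond is never broken.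

Step 11
Reactants: 20 (1S,2S,5R,6S)-2-[3,4-bis(benzyloxy)phenyl]-6-[3,4,5-tris(benzyloxy)phenyl]-3,7-dioxabicyclo[3.3.0]octan-8-one
Product: 21 (1S,2S,5R,6S)-2-(3,4-dihydroxyphenyl)-6-(3,4,5-trihydroxyphenyl)-3,7-dioxabicyclo[3.3.0]octan-8-one
Conditions: BCl3, C6HMe5, CH2Cl2, −78 °C; MeOH quench
Reagents that add atoms: none
Why: Lewis acid dealkylation of the five aryl benzyl ethers with pentamethylbenzene as a non-basic scavenger for the benzyl cations, at low temperature. It is chosen over hydrogenolysis to spare the two benzylic C–O bonds and over basic methods to spare the polyphenol.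

## Compound list

1 | methyl furan-2-carboxylate | COC(=O)c1ccco1 | starting material
2 | ethyl diazoacetate | CCOC(=O)C=[N+]=[N-] | starting material
3 | 6-ethyl 3-methyl (1R,5R,6R)-2-oxabicyclo[3.1.0]hex-3-ene-3,6-dicarboxylate (exo ester) | COC(=O)C1=C[C@@H]2[C@@H](C(=O)OCC)[C@@H]2O1 | intermediate
4 | ethyl (1R,2R,3R)-2-formyl-3-[(methoxyoxalyl)oxy]cyclopropane-1-carboxylate | O=C[C@@H]1[C@@H](C(=O)OCC)[C@@H]1OC(=O)C(=O)OC | intermediate
5 | 5-bromo-1,2,3-tris(benzyloxy)benzene | Brc1cc(OCc2ccccc2)c(OCc2ccccc2)c(OCc2ccccc2)c1 | starting material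
6 | [3,4,5-tris(benzyloxy)phenyl]magnesium bromide (not isolated) | Br[Mg]c1cc(OCc2ccccc2)c(OCc2ccccc2)c(OCc2ccccc2)c1 | intermediate
7 | tri(propan-2-yloxy)[3,4,5-tris(benzyloxy)phenyl]titanium (not isolated) | CC(C)O[Ti](OC(C)C)(OC(C)C)c1cc(OCc2ccccc2)c(OCc2ccccc2)c(OCc2ccccc2)c1 | intermediate
8 | ethyl (1R,2S,3R)-2-{(S)-hydroxy[3,4,5-tris(benzyloxy)phenyl]methyl}-3-[(methoxyoxalyl)oxy]cyclopropane-1-carboxylate | O[C@H](c1cc(OCc2ccccc2)c(OCc2ccccc2)c(OCc2ccccc2)c1)[C@@H]1[C@@H](C(=O)OCC)[C@@H]1OC(=O)C(=O)OC | intermediate
9 | ethyl (1R,2R,3R)-2-{(S)-[tert-butyl(dimethyl)silyl]oxy[3,4,5-tris(benzyloxy)phenyl]methyl}-3-[(methoxyoxalyl)oxy]cyclopropane-1-carboxylate | CC(C)(C)[Si](C)(C)O[C@H](c1cc(OCc2ccccc2)c(OCc2ccccc2)c(OCc2ccccc2)c1)[C@@H]1[C@@H](C(=O)OCC)[C@@H]1OC(=O)C(=O)OC | intermediate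
10 | ethyl (3S,4S)-4-{[tert-butyl(dimethyl)silyl]oxy}-3-formyl-4-[3,4,5-tris(benzyloxy)phenyl]butanoate (not isolated) | CCOC(=O)C[C@H](C=O)[C@H](O[Si](C)(C)C(C)(C)C)c1cc(OCc2ccccc2)c(OCc2ccccc2)c(OCc2ccccc2)c1 | intermediate
11 | ethyl (3R,4S)-4-{[tert-butyl(dimethyl)silyl]oxy}-3-(hydroxymethyl)-4-[3,4,5-tris(benzyloxy)phenyl]butanoate (not isolated) | CCOC(=O)C[C@H](CO)[C@H](O[Si](C)(C)C(C)(C)C)c1cc(OCc2ccccc2)c(OCc2ccccc2)c(OCc2ccccc2)c1 | intermediate
12 | (4R)-4-{(S)-[tert-butyl(dimethyl)silyl]oxy[3,4,5-tris(benzyloxy)phenyl]methyl}oxolan-2-one | O=C1OC[C@H]([C@H](O[Si](C)(C)C(C)(C)C)c2cc(OCc3ccccc3)c(OCc3ccccc3)c(OCc3ccccc3)c2)C1 | intermediate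
13 | 3,4-bis(benzyloxy)benzaldehyde | O=Cc1ccc(OCc2ccccc2)c(OCc2ccccc2)c1 | starting material
14 | (3S,4R)-3-{[3,4-bis(benzyloxy)phenyl](hydroxy)methyl}-4-{(S)-[tert-butyl(dimethyl)silyl]oxy[3,4,5-tris(benzyloxy)phenyl]methyl}oxolan-2-one (3,4-trans; both carbinol epimers, that centre left undefined) | O=C1OC[C@H]([C@H](O[Si](C)(C)C(C)(C)C)c2cc(OCc3ccccc3)c(OCc3ccccc3)c(OCc3ccccc3)c2)[C@H]1C(O)c1ccc(OCc2ccccc2)c(OCc2ccccc2)c1 | intermediate
15 | (2R,3R)-2-{(S)-[tert-butyl(dimethyl)silyl]oxy[3,4,5-tris(benzyloxy)phenyl]methyl}-3-{[3,4-bis(benzyloxy)phenyl](hydroxy)methyl}butane-1,4-diol (both carbinol epimers, that centre left undefined) | OC[C@H]([C@H](O[Si](C)(C)C(C)(C)C)c1cc(OCc2ccccc2)c(OCc2ccccc2)c(OCc2ccccc2)c1)[C@H](CO)C(O)c1ccc(OCc2ccccc2)c(OCc2ccccc2)c1 | intermediate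
16 | [(2S,3R,4R)-2-[3,4-bis(benzyloxy)phenyl]-4-{(S)-[tert-butyl(dimethyl)silyl]oxy[3,4,5-tris(benzyloxy)phenyl]methyl}oxolan-3-yl]methanol | OC[C@@H]1[C@@H](c2ccc(OCc3ccccc3)c(OCc3ccccc3)c2)OC[C@@H]1[C@H](O[Si](C)(C)C(C)(C)C)c1cc(OCc2ccccc2)c(OCc2ccccc2)c(OCc2ccccc2)c1 | intermediate
17 | (2S,3S,4R)-2-[3,4-bis(benzyloxy)phenyl]-4-{(S)-[tert-butyl(dimethyl)silyl]oxy[3,4,5-tris(benzyloxy)phenyl]methyl}oxolane-3-carbaldehyde (not isolated) | O=C[C@@H]1[C@@H](c2ccc(OCc3ccccc3)c(OCc3ccccc3)c2)OC[C@@H]1[C@H](O[Si](C)(C)C(C)(C)C)c1cc(OCc2ccccc2)c(OCc2ccccc2)c(OCc2ccccc2)c1 | intermediate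
18 | (2S,3S,4R)-2-[3,4-bis(benzyloxy)phenyl]-4-{(S)-[tert-butyl(dimethyl)silyl]oxy[3,4,5-tris(benzyloxy)phenyl]methyl}oxolane-3-carboxylic acid | OC(=O)[C@@H]1[C@@H](c2ccc(OCc3ccccc3)c(OCc3ccccc3)c2)OC[C@@H]1[C@H](O[Si](C)(C)C(C)(C)C)c1cc(OCc2ccccc2)c(OCc2ccccc2)c(OCc2ccccc2)c1 | intermediate
19 | (2S,3S,4R)-2-[3,4-bis(benzyloxy)phenyl]-4-{(S)-hydroxy[3,4,5-tris(benzyloxy)phenyl]methyl}oxolane-3-carboxylic acid (not isolated) | OC(=O)[C@@H]1[C@@H](c2ccc(OCc3ccccc3)c(OCc3ccccc3)c2)OC[C@@H]1[C@H](O)c1cc(OCc2ccccc2)c(OCc2ccccc2)c(OCc2ccccc2)c1 | intermediate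
20 | (1S,2S,5R,6S)-2-[3,4-bis(benzyloxy)phenyl]-6-[3,4,5-tris(benzyloxy)phenyl]-3,7-dioxabicyclo[3.3.0]octan-8-one | O=C1O[C@H](c2cc(OCc3ccccc3)c(OCc3ccccc3)c(OCc3ccccc3)c2)[C@H]2CO[C@H](c3ccc(OCc4ccccc4)c(OCc4ccccc4)c3)[C@@H]12 | intermediate
21 | (1S,2S,5R,6S)-2-(3,4-dihydroxyphenyl)-6-(3,4,5-trihydroxyphenyl)-3,7-dioxabicyclo[3.3.0]octan-8-one (CNP0290035.1) | O=C1O[C@H](c2cc(O)c(O)c(O)c2)[C@H]2CO[C@H](c3ccc(O)c(O)c3)[C@@H]12 | target

## Step count and least certain steps

Total: 11 steps. Longest linear sequence: 11 steps, from 1 and 2 to 21; 5 and 13 are purchased and enter at steps 3 and 6.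

**Step 1 (key step).** Carbene dimerisation may outrun addition to the electron-poor furan, the enantioselectivity may be insufficient, or the adduct may open to a dienal, because the substrate is a deactivated heteroarene and the product is a strained enol ether. Fallback, setting out from 1 and 2: cyclopropanation with the achiral catalyst Rh2(OAc)4 gives the racemic exo adduct, that is 3 together with its (1S,5S,6S) enantiomer F1. The two are separated by preparative chromatography on a chiral stationary phase, and the route is rejoined at 3.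

**Step 5.** The liberated aldehyde may enolise before hydride delivery, with epimerisation at C5 or β-elimination of the silyloxy group, or the silyl group may migrate from O7 to O3 and send the lactone to the wrong oxygen; both arise because an open-chain β-silyloxy aldehyde is exposed to base. Fallback, setting out from 8: the unprotected alcohol is treated with Ba(OH)2·8H2O in MeOH, so that the retro-aldol product lactonises at once on O7 to (2S,3S)-5-oxo-2-[3,4,5-tris(benzyloxy)phenyl]oxolane-3-carbaldehyde F2, in which the trans relation is also the thermodynamic one. NaBH4 gives (4R,5S)-4-(hydroxymethyl)-5-[3,4,5-tris(benzyloxy)phenyl]oxolan-2-one F3. Opening with Al(CH3)3 and MeNH(OMe)·HCl gives the (3R,4S)-4-hydroxy-3-(hydroxymethyl)-N-methoxy-N-methyl-4-[3,4,5-tris(benzyloxy)phenyl]butanamide F4, and TBSOTf with 2,6-lutidine gives its bis(tert-butyldimethylsilyl) ether F5. HF·pyridine at 0 °C removes the primary silyl ether selectively, and the γ-hydroxy amide lactonises with PPTS onto O3, rejoining the route at 12.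

**Step 3.** Facial selectivity may be poor with the titanium reagent, or the oxalyl group may transfer to the new alkoxide and trigger early ring opening; the stereochemical sense is known for Lewis-acid-mediated additions and is only inferred for a titanium aryl. Fallback, setting out from 8 as an epimer mixture: Dess–Martin oxidation gives the ketone ethyl (1R,2R,3R)-2-[3,4,5-tris(benzyloxy)benzoyl]-3-[(methoxyoxalyl)oxy]cyclopropane-1-carboxylate F6, and a Corey–Bakshi–Shibata reduction (2-methyl-CBS-oxazaborolidine, whichever enantiomer leads to the (S)-carbinol, with catecholborane) sets C6 by reagent control and returns to 8.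

**Step 9.** C1 may epimerise while aldehyde 17 exists, or the oxidation may stop at the aldehyde. Fallback, setting out from 16: Bu4NF removes the silyl ether to give the diol [(2S,3R,4R)-2-[3,4-bis(benzyloxy)phenyl]-4-{(S)-hydroxy[3,4,5-tris(benzyloxy)phenyl]methyl}oxolan-3-yl]methanol F7. TEMPO with PhI(OAc)2 in CH2Cl2 then oxidises the primary alcohol, the aldehyde is trapped at once by O7 as the cis-fused lactol (1S,2S,5R,6S)-2-[3,4-bis(benzyloxy)phenyl]-6-[3,4,5-tris(benzyloxy)phenyl]-3,7-dioxabicyclo[3.3.0]octan-8-ol F8, and this is oxidised further in the same flask, rejoining the route at 20.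

**Step 11.** The Lewis acid may ionise the benzylic C2–O3 bond, with epimerisation at C2 or capture of the cation by the scavenger, and the free polyphenol may oxidise on work-up. Fallback, setting out from 20: hydrogenolysis with H2 over Pd(OH)2/C in EtOAc–MeOH at rt, stopped when the benzyl ethers are consumed, gives 21 directly; it makes no new compound (F0).

## Further compounds

F1 | step 1 | 6-ethyl 3-methyl (1S,5S,6S)-2-oxabicyclo[3.1.0]hex-3-ene-3,6-dicarboxylate (enantiomer of 3) | COC(=O)C1=C[C@H]2[C@H](C(=O)OCC)[C@H]2O1
F2 | step 5 | (2S,3S)-5-oxo-2-[3,4,5-tris(benzyloxy)phenyl]oxolane-3-carbaldehyde | O=C1O[C@H](c2cc(OCc3ccccc3)c(OCc3ccccc3)c(OCc3ccccc3)c2)[C@@H](C=O)C1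
F3 | step 5 | (4R,5S)-4-(hydroxymethyl)-5-[3,4,5-tris(benzyloxy)phenyl]oxolan-2-one | O=C1O[C@H](c2cc(OCc3ccccc3)c(OCc3ccccc3)c(OCc3ccccc3)c2)[C@@H](CO)C1
F4 | step 5 | (3R,4S)-4-hydroxy-3-(hydroxymethyl)-N-methoxy-N-methyl-4-[3,4,5-tris(benzyloxy)phenyl]butanamide | CON(C)C(=O)C[C@H](CO)[C@H](O)c1cc(OCc2ccccc2)c(OCc2ccccc2)c(OCc2ccccc2)c1
F5 | step 5 | bis(tert-butyldimethylsilyl) ether of F4 | CON(C)C(=O)C[C@H](CO[Si](C)(C)C(C)(C)C)[C@H](O[Si](C)(C)C(C)(C)C)c1cc(OCc2ccccc2)c(OCc2ccccc2)c(OCc2ccccc2)c1
F6 | step 3 | ethyl (1R,2R,3R)-2-[3,4,5-tris(benzyloxy)benzoyl]-3-[(methoxyoxalyl)oxy]cyclopropane-1-carboxylate | O=C(c1cc(OCc2ccccc2)c(OCc2ccccc2)c(OCc2ccccc2)c1)[C@@H]1[C@@H](C(=O)OCC)[C@@H]1OC(=O)C(=O)OC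
F7 | step 9 | [(2S,3R,4R)-2-[3,4-bis(benzyloxy)phenyl]-4-{(S)-hydroxy[3,4,5-tris(benzyloxy)phenyl]methyl}oxolan-3-yl]methanol | OC[C@@H]1[C@@H](c2ccc(OCc3ccccc3)c(OCc3ccccc3)c2)OC[C@@H]1[C@H](O)c1cc(OCc2ccccc2)c(OCc2ccccc2)c(OCc2ccccc2)c1
F8 | step 9 | (1S,2S,5R,6S)-2-[3,4-bis(benzyloxy)phenyl]-6-[3,4,5-tris(benzyloxy)phenyl]-3,7-dioxabicyclo[3.3.0]octan-8-ol (both C8 epimers) | OC1O[C@H](c2cc(OCc3ccccc3)c(OCc3ccccc3)c(OCc3ccccc3)c2)[C@H]2CO[C@H](c3ccc(OCc4ccccc4)c(OCc4ccccc4)c3)[C@@H]12
F0 | step 11 | none | none
A1 | alternative 1 | (5R)-5-[(1R,2S,5R)-menthyloxy]furan-2(5H)-one | O=C1C=C[C@H](O[C@@H]2C[C@H](C)CC[C@H]2C(C)C)O1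
A2 | alternative 1 | 2-[3,4,5-tris(benzyloxy)phenyl]-1,3-dithiane | C1CSC(SC1)c1cc(OCc2ccccc2)c(OCc2ccccc2)c(OCc2ccccc2)c1
A3 | alternative 1 | trans,trans 5-menthyloxy-4-{2-[3,4,5-tris(benzyloxy)phenyl]-1,3-dithian-2-yl}-3-{[3,4-bis(benzyloxy)phenyl](hydroxy)methyl}oxolan-2-one (carbinol epimer drawn arbitrarily) | O=C1O[C@@H](O[C@@H]2C[C@H](C)CC[C@H]2C(C)C)[C@H](C2(SCCCS2)c5cc(OCc6ccccc6)c(OCc6ccccc6)c(OCc6ccccc6)c5)[C@H]1[C@H](O)c5ccc(OCc6ccccc6)c(OCc6ccccc6)c5
A4 | alternative 2 | (3S)-3-[3,4-bis(benzyloxy)phenyl]-3-{(E)-3-[3,4,5-tris(benzyloxy)phenyl]prop-2-enyloxy}propanoyl chloride | O=C(Cl)C[C@@H](c1ccc(OCc2ccccc2)c(OCc2ccccc2)c1)OC/C=C/c1cc(OCc2ccccc2)c(OCc2ccccc2)c(OCc2ccccc2)c1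
A5 | alternative 2 | ketene derived from A4 | O=C=C[C@@H](c1ccc(OCc2ccccc2)c(OCc2ccccc2)c1)OC/C=C/c1cc(OCc2ccccc2)c(OCc2ccccc2)c(OCc2ccccc2)c1
A6 | alternative 2 | 2-[3,4-bis(benzyloxy)phenyl]-7-[3,4,5-tris(benzyloxy)phenyl]-3-oxabicyclo[3.2.0]heptan-6-one | O=C1[C@H](c5cc(OCc6ccccc6)c(OCc6ccccc6)c(OCc6ccccc6)c5)[C@H]2CO[C@H](c5ccc(OCc6ccccc6)c(OCc6ccccc6)c5)[C@@H]12
A7 | alternative 3 | mixed methyl acetal of (E)-3-[3,4-bis(benzyloxy)phenyl]prop-2-enal with oxiran-2-yl[3,4,5-tris(benzyloxy)phenyl]methanol (epoxide and acetal centres undefined) | COC(/C=C/c1ccc(OCc2ccccc2)c(OCc2ccccc2)c1)O[C@H](c1cc(OCc2ccccc2)c(OCc2ccccc2)c(OCc2ccccc2)c1)C1CO1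
A8 | alternative 3 | 8-methoxy-2-[3,4-bis(benzyloxy)phenyl]-6-[3,4,5-tris(benzyloxy)phenyl]-3,7-dioxabicyclo[3.3.0]octane (epimers at the acetal carbon) | COC1O[C@H](c5cc(OCc6ccccc6)c(OCc6ccccc6)c(OCc6ccccc6)c5)[C@H]2CO[C@H](c5ccc(OCc6ccccc6)c(OCc6ccccc6)c5)[C@@H]12
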